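## Retrosynthetic overview

1. Target 27, (13R)-6β-acetoxy-13-hydroxylabda-8,14-dien-7-one, comes from acetylation and desilylation of an 8-en-7-one. That enone arises by oxidative 1,3-transposition of a C9 tertiary allylic alcohol, formed by adding a C11–C16 organocerium (C13 taken from (R)-linalool) to the C9 ketone of 14.
2. Ketone 14 comes from α-face hydride reduction of the 7-ene-6,9-dione 12, made by γ-oxidation (C6) of enone 11, itself obtained by removing the C1 carbonyl of dione 8.
3. Dione 8 comes from closing ring A onto a finished ring B through the C3–C4 bond. The route rests on C4, the quaternary gem-dimethyl carbon of ring A bonded to ring-fusion carbon C5: C4 is the tertiary radical carbon that the isopropenyl group of carvone becomes, and C5/C10 are C5/C6 of the carvone ring.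
4. Precursor 7 comes from (R)-carvone by α′-methylation, aldol addition to acrolein anti to isopropenyl (sets C10) and oxidation. Ring order: ring B from carvone, then ring A in the key step.

Key step: step 4

Remarks on the chemistry (assumptions):
- Labdane numbering is used for the bicyclic compounds (C1–C10 ring carbons, methyls on C4, C4, C8 and C10, side chain C11–C16). α is the face of H-5, β the face of the C10 methyl.
- Where a stereocentre is destroyed later (C6 of 3, C1 of 9 and 10, C9 of 24), the expected major epimer is named and drawn; either epimer serves. The carbinol carbon of 6 and the ozonide carbon of 17 are left undefined.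
- Commercial (R)-(−)-linalool of high enantiomeric purity is assumed.

## Route

Step 1
Reactants: 1 (R)-carvone
Product: 3 trans-6-methylcarvone, via lithium dienolate 2 (not isolated)
Conditions: LiN(iPr)2, THF, −78 °C; then MeI, −78 to 0 °C
Reagents that add atoms: iodomethane CI
Why: Kinetic deprotonation at the α′-carbon (C6) gives the cross-conjugated dienolate, and its C-alkylation by MeI (enolate alkylation) should occur mainly anti to the isopropenyl group; the new C6 centre is made planar again in step 2, so its configuration does not matter.

Step 2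
Reactants: 3 trans-6-methylcarvone; 4 acrolein
Product: 6 6-(1-hydroxyprop-2-en-1-yl)-6-methylcarvone (hydroxyallyl arm trans to isopropenyl), via lithium enolate 5 (not isolated)
Conditions: LiN(iPr)2, THF, −78 °C; then 4, −78 °C; AcOH quench at −78 °C
Reagents that add atoms: none
Why: The tetrasubstituted lithium enolate should undergo a kinetic aldol 1,2-addition to acrolein on the face anti to the neighbouring isopropenyl group, which fixes the quaternary carbon (the future C10) with methyl cis and the new three-carbon arm trans to isopropenyl, while the carbinol centre (a mixture) is removed in step 3 and the cold acidic quench forestalls retro-aldol cleavage.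

Step 3
Reactants: 6 aldol adduct
Product: 7 (5S,6R)-6-acryloyl-2,6-dimethyl-5-(prop-1-en-2-yl)cyclohex-2-en-1-one
Conditions: Dess–Martin periodinane, CH2Cl2, 0 °C to rt
Reagents that add atoms: none
Why: Dess–Martin oxidation converts the secondary allylic alcohol into the vinyl ketone under neutral, non-nucleophilic conditions that should spare the base-sensitive quaternary 1,3-dicarbonyl unit and touch no stereocentre.

Step 4
Reactants: 7 acryloyl ketone
Product: 8 11-nordrim-7-ene-1,9-dione (trans-fused, 5α-H, 10β-CH3)
Conditions: Fe(acac)3 (0.3 equiv), PhSiH3 (2.5 equiv), EtOH/ethylene glycol, 0.02 M, 60 °C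
Reagents that add atoms: none
Why: Fe(acac)3 and PhSiH3 in ethanol should generate an iron hydride that transfers a hydrogen atom to the CH2 terminus of the electron-rich 1,1-disubstituted isopropenyl group, and the resulting nucleophilic tertiary radical at C4 adds to the unsubstituted terminus (C3) of the acryloyl group, after which the α-keto radical at C2 is reduced by divalent iron to the enolate and protonated by the solvent. The closest known reaction type is the Fe(acac)3/PhSiH3 reductive olefin coupling (a hydrogen-atom-transfer-initiated Giese addition) run intramolecularly. Ring A closes by formation of the C3–C4 bond in the 6-endo-trig mode. No new stereocentre arises, since C4 becomes the gem-dimethyl carbon and C2 a methylene; the trans ring fusion is dictated by the trans C5 and C10 arms set in steps 1 and 2, which can only be bridged from the diequatorial conformer of ring B. The step needs hydrogen-atom transfer to the isopropenyl group and not to the two enone double bonds, which their electron-poor character secures, and attack at C3 and nowhere else, which is secured because 5-exo attack at C2 is polarity-mismatched and attack on the ring-B enone would require a four-membered ring.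

Step 5
Reactants: 8 11-nordrim-7-ene-1,9-dione
Product: 9 1β-hydroxy-11-nordrim-7-en-9-one
Conditions: NaBH4 (0.5 equiv), EtOH, −20 to 0 °C
Reagents that add atoms: none
Why: Chemoselective NaBH4 1,2-reduction should take place at the saturated C1 ketone, which is more electrophilic than the cross-conjugated, α-methylated C9 enone carbonyl, with axial hydride delivery from the α-face giving the 1β (equatorial) alcohol, a centre removed in step 7.

Step 6
Reactants: 9 1β-hydroxy-11-nordrim-7-en-9-one
Product: 10 O-(9-oxo-11-nordrim-7-en-1β-yl) imidazole-1-carbothioate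
Conditions: 1,1'-thiocarbonyldiimidazole, DMAP (cat.), ClCH2CH2Cl, 70 °C
Reagents that add atoms: 1,1'-thiocarbonyldiimidazole S=C(n1ccnc1)n1ccnc1
Why: Thioacylation of the secondary alcohol with thiocarbonyldiimidazole proceeds without strong base, so no alkoxide is formed that could open the β-hydroxy ketone by retro-aldol cleavage; C1 is not inverted.

Step 7
Reactants: 10 imidazole-1-carbothioate
Product: 11 11-nordrim-7-en-9-one
Conditions: Bu3SnH (ca. 0.3 M), AIBN (cat.), toluene, 100 °C
Reagents that add atoms: none
Why: Barton–McCombie deoxygenation: addition of Bu3Sn• to the thiocarbonyl group and β-scission give the C1 radical, which is reduced by Bu3SnH kept at high concentration so that hydrogen transfer outruns 1,2-acyl migration of this β-keto radical, and the C1 stereocentre disappears.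

Step 8
Reactants: 11 11-nordrim-7-en-9-one
Product: 12 11-nordrim-7-ene-6,9-dione
Conditions: Rh2(cap)4 (cat.; cap = caprolactamate, C6H10NO), t-BuOOH (70% aq.), ClCH2CH2Cl, 40 °C
Reagents that add atoms: tert-butyl hydroperoxide CC(C)(C)OO
Why: In this catalytic allylic oxidation (enone to ene-dione with Rh2(cap)4 and t-BuOOH) the tert-butylperoxyl radical should abstract hydrogen from C6, the only secondary allylic (γ) position, rather than from the primary C8 methyl, and the mixed peroxide formed at C6 collapses to the ketone; no stereocentre is created and the trans ring fusion at C5, now α to a carbonyl, is the more stable one.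

Step 9
Reactants: 12 11-nordrim-7-ene-6,9-dione
Product: 13 6β-hydroxy-11-nordrim-7-en-9-one
Conditions: NaBH4, CeCl3·7H2O, MeOH, −78 °C
Reagents that add atoms: none
Why: Luche 1,2-reduction should select the C6 carbonyl, which unlike C9 is not flanked by the quaternary C10 and the methyl-bearing C8 (the same steric bias directs nucleophiles to C4 of 2,6,6-trimethylcyclohex-2-ene-1,4-dione), and hydride should enter from the α-face because the β-face is screened by the syn-axial methyls on C4 and C10, setting the axial 6β-hydroxyl.

Step 10
Reactants: 13 6β-hydroxy-11-nordrim-7-en-9-one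
Product: 14 6β-(triethylsilyloxy)-11-nordrim-7-en-9-one
Conditions: Et3SiOTf, 2,6-lutidine, CH2Cl2, −78 to 0 °C
Reagents that add atoms: triethylsilyl trifluoromethanesulfonate CC[Si](CC)(CC)OS(=O)(=O)C(F)(F)F
Why: O-silylation with the highly reactive silyl triflate and 2,6-lutidine should overcome the hindrance of the axial 6β-hydroxyl and masks it for the organometallic addition and the chromium oxidation; no stereocentre changes.

Step 11
Reactants: 15 (R)-linalool
Product: 16 (R)-linalool tert-butyldimethylsilyl ether
Conditions: t-BuMe2SiOTf, 2,6-lutidine, CH2Cl2, 0 °C to rt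
Reagents that add atoms: tert-butyldimethylsilyl trifluoromethanesulfonate CC(C)(C)[Si](C)(C)OS(=O)(=O)C(F)(F)F
Why: O-silylation of the tertiary allylic alcohol needs the silyl triflate, and the bulky tert-butyldimethylsilyl group is chosen because it resists 1,4 O-to-C silyl migration in the γ-silyloxy alkyllithium of step 15; C13 is untouched.

Step 12
Reactants: 16 (R)-linalool tert-butyldimethylsilyl ether
Product: 18 (R)-4-(tert-butyldimethylsilyloxy)-4-methylhex-5-enal, via secondary ozonide 17 (not isolated)
Conditions: O3 (1 equiv, indicator dye), CH2Cl2, −78 °C; then PPh3, −78 °C to rt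
Reagents that add atoms: ozone [O-][O+]=O
Why: Ozonolysis: electrophilic ozone, dosed to one equivalent against an indicator dye, should cleave the electron-rich trisubstituted double bond much faster than the monosubstituted vinyl group on the hindered oxygenated quaternary carbon, and PPh3 reduces the ozonide to the aldehyde.

Step 13
Reactants: 18 (R)-4-(tert-butyldimethylsilyloxy)-4-methylhex-5-enal
Product: 19 (R)-4-(tert-butyldimethylsilyloxy)-4-methylhex-5-enoic acid
Conditions: NaClO2, NaH2PO4, 2-methyl-2-butene, t-BuOH/H2O, 0 °C to rt
Reagents that add atoms: sodium chlorite [Na+].[O-]Cl=O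
Why: Pinnick oxidation converts the aldehyde into the acid with chlorous acid while 2-methyl-2-butene traps the hypochlorous acid formed, so that the vinyl group and the silyl ether survive.

Step 14
Reactants: 19 (R)-4-(tert-butyldimethylsilyloxy)-4-methylhex-5-enoic acid
Product: 21 (R)-tert-butyl[(5-iodo-3-methylpent-1-en-3-yl)oxy]dimethylsilane, via Barton ester 20 (not isolated)
Conditions: 1-hydroxypyridine-2(1H)-thione, DCC, DMAP (cat.), CH2Cl2, dark, 0 °C to rt; then CHI3, hν (tungsten-filament lamp), rt
Reagents that add atoms: iodoform IC(I)I
Why: Barton decarboxylation: the thiohydroxamate ester fragments under light in a radical chain, the acyloxy radical loses CO2, and the primary C11 radical abstracts iodine from iodoform faster than it could cyclise onto the vinyl group (4-exo), which removes the surplus carbon and installs the handle for metalation.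

Step 15
Reactants: 21 (R)-tert-butyl[(5-iodo-3-methylpent-1-en-3-yl)oxy]dimethylsilane; 14 6β-(triethylsilyloxy)-11-nordrim-7-en-9-one
Product: 24 (13R)-13-(tert-butyldimethylsilyloxy)-6β-(triethylsilyloxy)labda-7,14-dien-9-ol, via alkyllithium 22 (not isolated), via alkylcerium dichloride 23 (not isolated)
Conditions: 21, t-BuLi (2 equiv), Et2O/pentane, −78 °C; CeCl3 (anhydrous), THF, −78 °C; then 14, −78 to −40 °C; H2O/aq. NH4Cl work-up
Reagents that add atoms: none
Why: Iodine–lithium exchange followed by transmetalation to cerium gives a strongly nucleophilic but weakly basic reagent (organocerium 1,2-addition) that should add to the hindered C9 carbonyl, which has no α-hydrogen, without conjugate addition or γ-deprotonation; the C9 centre, expected from α-face attack anti to the C10 methyl, is destroyed in step 16.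

Step 16
Reactants: 24 labda-7,14-dien-9-ol bis-silyl ether
Product: 25 (13R)-13-(tert-butyldimethylsilyloxy)-6β-(triethylsilyloxy)labda-8,14-dien-7-one
Conditions: pyridinium chlorochromate (C5H5NH[CrO3Cl]), 4 Å molecular sieves, CH2Cl2, rt
Reagents that add atoms: pyridinium chlorochromate [O-][Cr](=O)(=O)Cl.c1cc[nH+]cc1
Why: Dauben–Michno oxidative transposition: the chromate ester of the tertiary allylic alcohol should undergo a [3,3] shift to C7 and be oxidised there, giving the tetrasubstituted C8=C9 enone with the side chain on C9, while the silyl ethers keep the C6 and C13 oxygens out of the reaction and the non-basic medium leaves C6 (now α to the ketone) unepimerised.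

Step 17
Reactants: 25 bis-silyl ether of the 8-en-7-one
Product: 26 (13R)-6β,13-dihydroxylabda-8,14-dien-7-one
Conditions: HF·pyridine, pyridine, THF, 0 °C to rt
Reagents that add atoms: none
Why: Fluoride-driven desilylation (strong Si–F bond) in a pyridine-buffered, weakly acidic medium should remove both silyl groups without enolising the C7 ketone toward C6, so the axial 6β configuration is kept, and without ionising the tertiary allylic alcohol.

Step 18
Reactants: 26 (13R)-6β,13-dihydroxylabda-8,14-dien-7-one
Product: 27 (13R)-6β-acetoxy-13-hydroxylabda-8,14-dien-7-one (CNP0328351.1)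
Conditions: Ac2O, pyridine, DMAP (cat.), CH2Cl2, 0 °C to rt
Reagents that add atoms: acetic anhydride CC(=O)OC(C)=O
Why: DMAP-catalysed O-acetylation should occur at the secondary 6β-hydroxyl and not at the far less reactive tertiary allylic 13-hydroxyl, under conditions too mild to epimerise C6.

## Compound list

1 | (R)-carvone, (5R)-2-methyl-5-(prop-1-en-2-yl)cyclohex-2-en-1-one | CC1=CC[C@H](CC1=O)C(C)=C | starting material
2 | lithium dienolate of 1 (O–Li on C1, double bonds C1=C6 and C2=C3) | CC1=CC[C@H](C=C1O[Li])C(C)=C | intermediate (not isolated)
3 | trans-6-methylcarvone, (5R,6S)-2,6-dimethyl-5-(prop-1-en-2-yl)cyclohex-2-en-1-one | C[C@H]1[C@H](C(C)=C)CC=C(C)C1=O | intermediate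
4 | acrolein (prop-2-enal) | C=CC=O | starting material
5 | lithium enolate of 3 (O–Li on C1, tetrasubstituted C1=C6) | CC1=CC[C@H](C(C)=C1O[Li])C(C)=C | intermediate (not isolated)
6 | (5S,6R)-6-(1-hydroxyprop-2-en-1-yl)-2,6-dimethyl-5-(prop-1-en-2-yl)cyclohex-2-en-1-one, carbinol epimers | C=CC(O)[C@@]1(C)[C@H](C(C)=C)CC=C(C)C1=O | intermediate
7 | (5S,6R)-6-acryloyl-2,6-dimethyl-5-(prop-1-en-2-yl)cyclohex-2-en-1-one (acryloyl trans to isopropenyl) | C=CC(=O)[C@@]1(C)[C@H](C(C)=C)CC=C(C)C1=O | intermediate
8 | 11-nordrim-7-ene-1,9-dione (trans-fused, 5α-H, 10β-CH3) | O=C1CCC(C)(C)[C@@H]2CC=C(C)C(=O)[C@@]12C | intermediate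
9 | 1β-hydroxy-11-nordrim-7-en-9-one | O[C@@H]1CCC(C)(C)[C@@H]2CC=C(C)C(=O)[C@@]12C | intermediate
10 | O-(9-oxo-11-nordrim-7-en-1β-yl) imidazole-1-carbothioate | S=C(O[C@@H]1CCC(C)(C)[C@@H]2CC=C(C)C(=O)[C@@]12C)n1ccnc1 | intermediate
11 | 11-nordrim-7-en-9-one | C1CCC(C)(C)[C@@H]2CC=C(C)C(=O)[C@@]12C | intermediate
12 | 11-nordrim-7-ene-6,9-dione | C1CCC(C)(C)[C@@H]2C(=O)C=C(C)C(=O)[C@@]12C | intermediate
13 | 6β-hydroxy-11-nordrim-7-en-9-one | C1CCC(C)(C)[C@@H]2[C@H](O)C=C(C)C(=O)[C@@]12C | intermediate
14 | 6β-(triethylsilyloxy)-11-nordrim-7-en-9-one | C1CCC(C)(C)[C@@H]2[C@H](O[Si](CC)(CC)CC)C=C(C)C(=O)[C@@]12C | intermediate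
15 | (R)-linalool | C=C[C@](C)(O)CCC=C(C)C | starting material
16 | (R)-linalool tert-butyldimethylsilyl ether | C=C[C@](C)(O[Si](C)(C)C(C)(C)C)CCC=C(C)C | intermediate
17 | secondary ozonide (1,2,4-trioxolane) of the trisubstituted double bond of 16 | C=C[C@](C)(O[Si](C)(C)C(C)(C)C)CCC1OOC(C)(C)O1 | intermediate (not isolated)
18 | (R)-4-(tert-butyldimethylsilyloxy)-4-methylhex-5-enal | C=C[C@](C)(O[Si](C)(C)C(C)(C)C)CCC=O | intermediate
19 | (R)-4-(tert-butyldimethylsilyloxy)-4-methylhex-5-enoic acid | C=C[C@](C)(O[Si](C)(C)C(C)(C)C)CCC(=O)O | intermediate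
20 | 2-thioxopyridin-1(2H)-yl ester of 19 (Barton ester) | C=C[C@](C)(O[Si](C)(C)C(C)(C)C)CCC(=O)ON1C=CC=CC1=S | intermediate (not isolated)
21 | (R)-tert-butyl[(5-iodo-3-methylpent-1-en-3-yl)oxy]dimethylsilane | C=C[C@](C)(O[Si](C)(C)C(C)(C)C)CCI | intermediate
22 | primary alkyllithium from 21 | C=C[C@](C)(O[Si](C)(C)C(C)(C)C)CC[Li] | intermediate (not isolated)
23 | alkylcerium dichloride from 22 | C=C[C@](C)(O[Si](C)(C)C(C)(C)C)CC[Ce](Cl)Cl | intermediate (not isolated)
24 | (13R)-13-(tert-butyldimethylsilyloxy)-6β-(triethylsilyloxy)labda-7,14-dien-9-ol (9β-OH drawn) | C1CCC(C)(C)[C@@H]2[C@H](O[Si](CC)(CC)CC)C=C(C)[C@@](O)(CC[C@@](C)(O[Si](C)(C)C(C)(C)C)C=C)[C@@]12C | intermediate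
25 | (13R)-13-(tert-butyldimethylsilyloxy)-6β-(triethylsilyloxy)labda-8,14-dien-7-one | C=C[C@](C)(O[Si](C)(C)C(C)(C)C)CCC1=C(C)C(=O)[C@@H](O[Si](CC)(CC)CC)[C@H]2C(C)(C)CCC[C@]12C | intermediate
26 | (13R)-6β,13-dihydroxylabda-8,14-dien-7-one | C=C[C@](C)(O)CCC1=C(C)C(=O)[C@@H](O)[C@H]2C(C)(C)CCC[C@]12C | intermediate
27 | (13R)-6β-acetoxy-13-hydroxylabda-8,14-dien-7-one (CNP0328351.1) | C=C[C@](C)(O)CCC1=C(C)C(=O)[C@@H](OC(C)=O)[C@H]2C(C)(C)CCC[C@]12C | target

## Step count and risks

Total step count: 18. Longest linear sequence: 14 steps (steps 1–10 and 15–18, from (R)-carvone); the side chain takes 4 steps (11–14) from (R)-linalool.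

Steps most likely to fail:

1. Step 4 (radical ring closure). Hydrogen-atom transfer may go to the acryloyl double bond and simply reduce it, the tertiary radical may be reduced before it cyclises, or the vinyl ketone may oligomerise. Fallback: the radical site is fixed by a carbon–bromine bond and the chain is run with a tin hydride. Setting out from 7, HBr in AcOH/CH2Cl2 at 0 °C should add to the isopropenyl group (Markovnikov) and to the vinyl ketone (conjugate addition) to give the bis-hydrobromide F1. Et3N in CH2Cl2 at 0 °C should remove HBr from the β-bromo ketone only (E1cB), returning the acryloyl group in the tertiary bromide F2. Slow addition of Bu3SnH with AIBN in benzene at 80 °C should then abstract bromine, and the same C4 radical closes ring A in the 6-endo mode to give 8, where the route is rejoined.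

2. Step 8 (oxidation at C6). Hydrogen abstraction may take place at the C8 methyl, or the hindered C6 position may react so slowly that the catalyst is consumed and over-oxidation sets in. Fallback: C6 is activated as the terminus of a dienolate instead of by radical abstraction. Setting out from 11, KN(SiMe3)2 in THF at −78 °C can only remove a C6 hydrogen (C10 is quaternary), and O-silylation with t-BuMe2SiCl should give the 9-(tert-butyldimethylsilyloxy)-11-nordrima-6,8-diene F3. Singlet oxygen (O2, tetraphenylporphyrin, visible light, CH2Cl2, −78 °C) should add across C6 and C9 of this ring-B cyclohexadiene in a [4+2] cycloaddition to give the 6,9-epidioxide F4. Et3N should then trigger a Kornblum–DeLaMare fragmentation (loss of the C6 hydrogen, O–O cleavage, loss of silanol from C9) to the ene-dione 12, where the route is rejoined.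

3. Step 9 (reduction of the ene-dione). Discrimination between the two carbonyl groups may be poor, so that C9 is reduced as well. Fallback: both carbonyls are reduced and C9 alone is re-oxidised. Setting out from 12, excess NaBH4/CeCl3·7H2O in MeOH at −20 °C should give the 11-nordrim-7-ene-6β,9β-diol F5 (hydride from the α-face at both carbons). MnO2 in CH2Cl2 at rt should oxidise only the pseudo-equatorial 9β-hydroxyl, whose carbinol C–H bond is aligned with the π-system, and leave the screened pseudo-axial 6β-hydroxyl, giving 13, where the route is rejoined.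

Further compounds
F1 | step 4 | bis-hydrobromide of 7 (tertiary bromide at C4, 3-bromopropanoyl group on C10) | BrCCC(=O)[C@@]1(C)[C@H](C(C)(C)Br)CC=C(C)C1=O
F2 | step 4 | tertiary bromide with the acryloyl group restored | C=CC(=O)[C@@]1(C)[C@H](C(C)(C)Br)CC=C(C)C1=O
F3 | step 8 | 9-(tert-butyldimethylsilyloxy)-11-nordrima-6,8-diene | C1CCC(C)(C)[C@@H]2C=CC(C)=C(O[Si](C)(C)C(C)(C)C)[C@@]12C
F4 | step 8 | 6,9-epidioxide of F3 (peroxide bridge C6–O–O–C9, silyloxy on C9) | C1CCC(C)(C)[C@@H]2C3C=C(C)C(O[Si](C)(C)C(C)(C)C)(OO3)[C@@]12C
F5 | step 9 | 11-nordrim-7-ene-6β,9β-diol | C1CCC(C)(C)[C@@H]2[C@H](O)C=C(C)[C@H](O)[C@@]12C
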